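(The numbers in the tables were generated by integration on assumed constants; scatter was added.)

Alder is read at 320 min, twice the last ash time, and it carries the ash charge, so the ash curve serves as alder's first half.

| setting | ash | larch | birch | elm | alder |
|---|---|---|---|---|---|
| Xa | 0.400 M | 0.240 M | 0.400 M | 0.800 M | 0.400 M |
| Xb | 1.20 M | 1.04 M | 1.80 M | 1.20 M | 1.20 M |
| time |  |  |  |  | 320 min |

| run | time / min | [Xp] / M |
|---|---|---|
| ash run | 6.4 | 8 × 10⁻⁴ |
| ash run | 12 | 0.0028 |
| ash run | 23 | 0.0185 |
| ash run | 44 | 0.0541 |
| ash run | 84 | 0.1074 |
| ash run | 160 | 0.1477 |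
| larch run | 6.4 | 0.0011 |
| larch run | 12 | 0.0047 |
| larch run | 23 | 0.0099 |
| larch run | 44 | 0.0246 |
| larch run | 84 | 0.0584 |
| larch run | 160 | 0.0903 |
| birch run | 6.4 | 0.0055 |
| birch run | 12 | 0.0111 |
| birch run | 23 | 0.0312 |
| birch run | 44 | 0.0706 |
| birch run | 84 | 0.1346 |
| birch run | 160 | 0.1822 |
| elm run | 6.4 | 0.0091 |
| elm run | 12 | 0.0107 |
| elm run | 23 | 0.0379 |
| elm run | 44 | 0.0939 |
| elm run | 84 | 0.1961 |
| elm run | 160 | 0.2707 |

(readings scatter by 0.002 M)

- how the opening rate goes with [Xb] round the charge of the ash run: the exponent of the rate at two percent of Xa gone to Xp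
- how the opening rate goes with [Xa] round the charge of the ash run: the exponent of the rate at two percent of Xa gone to Xp (one fixed amount of Xp, the same in the runs compared)
- Xp in the alder run at 320 min, as a share of the Xa charged

- Overall: Xa + Xb -> Xp.
- Constant volume, constant temperature.
- "The second partner" is Xb.
- An order is taken over about fifteen percent of the charge, up and down.

In ash the net rate of Xp falls from 0.00133 M min⁻¹ between 44 min and 84 min to 5.30 × 10⁻⁴ M min⁻¹ between 84 min and 160 min, while mean [Xp] in those stretches rises from 0.0808 M to 0.128 M. Take the net rate as feed minus k[Xp], with k a first-order loss constant of Xp.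

Two extreme versions can be solved at once. With k zero the feed does all the slowing and Xp stays once formed, so alder stands at or above the last ash reading, 36.9 % of the charge. With a constant feed the loss does all the slowing:

k_max = 0.0171 min⁻¹

This reckoning places the real flask between them: counted from mean [Xp], [Xa] drops by about 14.7 % between those stretches, so the feed is not taken as constant. The reckoning does not divide the slowing further and assumes k = 0.00857 min⁻¹, half of k_max.

The curve is then replaced by its mean. A straight chord up to the last ash reading, followed by a flat tail to 320 min, gives the mean [Xp] over the whole time, 0.111 M. The chord lies under the ash reading at 84 min, and a flat tail lies over a falling curve, so these errors oppose each other. The balance is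

[Xp] at the reading = Xp made − k × mean [Xp] × time

Counting the whole charge as made, this reckoning puts alder near 24.0 %, below the last ash reading.

The forecast, which differs from this reckoning, gave an order of 0.5 in [Xb], an order of 0.9 in [Xa] and 43 % for alder, and read the slowing as “a catalyst or active species dying with time”.

The simulation gives an order of 0.54 in [Xb], an order of 0.60 in [Xa] and 27.8 % for alder.

    Xa + Xb → Xi (0.01500 M⁻¹ min⁻¹)
    Xi → Xp (0.01446 min⁻¹)
    Xb → G (0.007440 min⁻¹)
    Xp → E (0.005424 min⁻¹)

Alder's shortfall comes mainly from the path from Xp to E: alder stands at 27.8 %, and the same run without that path reaches 77.2 %. With k4 at 0.00542 min⁻¹ and the mean 0.111 M, alder's loss over 320 min comes to 48.1 % of the charge, against a simulated effect of 49 percentage points.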